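## Structural features

The target is a 3,3''-linked biflavanone: two 2-(4-methoxyphenyl)chroman-4-one units joined by one bond between C3 of unit 1 (5,7-dihydroxy ring A) and C3'' of unit 2 (5''-hydroxy-7''-methoxy ring A). The four stereocentres C2, C3, C3'' and C2'' are contiguous and read (2S,3R,3''S,2''S): unit 1 is 2,3-trans (diequatorial) and unit 2 is 2'',3''-cis, the less stable arrangement. C3 and C3'' both lie α to aryl ketones and can epimerise by enolisation. Each pyranone ring can also open by E1cB loss of its phenoxide, which would erase C2 or C2'', and the C2–O1 and C2''–O1'' bonds are 4-methoxybenzylic ethers, sensitive to strong acid and to hydrogenolysis. The two ring A units differ only in that the oxygen at C7'' is methylated, so the phenols must be told apart. The real difficulty is the kinetic cis unit 2 next to the trans unit 1 with the correct C3/C3'' relation, made and carried on without exposing C3'' to base. The key step uses the benzene ring A of unit 2 (C4a'', C5'', C6'', C7'', C8'', C8a''): its 1,3-dioxygenated arc C5''–C8'' is added as a diene across the C4a''=C8a'' bond of a 2,3-cis-dihydropyran-4-one that already holds all four stereocentres, and the two different oxygen functions of the diene become the C5'' hydroxyl and the C7'' methoxy group.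

## Logic of the disconnections

22 to 21. The two aryl O–benzyl bonds at O5 and O7 of unit 1 are cut. These phenols must be masked through silylations, a radical alkylation and Lewis acids, and benzyl ethers come off under neutral conditions, the only kind the cis C3'' centre and the ring-opening-prone pyranones tolerate. Unit 2 needs no protection because its hydroxyl appears only in the preceding step. The gain is small, but it leaves every skeletal and stereochemical problem to earlier stages. The forward step must stop at O–benzyl cleavage and spare the benzylic C2–O1 and C2''–O1'' bonds and the ketones.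

21 to 15 and 18. The bonds C8a''–C8'' and C4a''–C5'' are cut, which removes ring A of unit 2. This ring is the only place where the two halves differ, and a diene with one ketene acetal oxygen and one enol ether oxygen delivers the hydroxyl/methoxy pattern by construction. The cut also takes the arene away from the stage at which the cis relation is set, so the cis unit can be made as a monocyclic dihydropyranone. The gain is one ring and four carbons. The demand is heavy: 15 is only a moderate dienophile, the orientation must be as drawn, the liberated HBr must be buffered, and C3'' must survive.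

18 to 17 to 16. The O–Si bond and then the enol ether O–CH3 bond are cut, which leads to a commercial β-keto ester. The forward steps are an O-methylation and a γ-deprotonation with O-silylation.

15 to 11 and 12. The bonds O1''–C2'' and C2''–C3'' (a hetero-[4+2] retron) and the C4a''–Br bond are cut. The cis C2''/C3'' relation is the contra-thermodynamic element, and an endo cycloaddition of an aldehyde to a diene terminus with an outward substituent gives it kinetically, with no enolisable stage before a neutral work-up. The bromine is put on the enol silane of the cycloadduct 13, the only electron-rich alkene present; brominating a finished enone would compete with bromination of the benzyloxy arene. Two stereocentres and one ring are removed. The forward step needs endo selectivity, the correct diene face relative to C3, and a Lewis acid mild enough to keep the enol silane.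

11 to 10, then 10 to 7 and 9 (9 from 8). The O–Si bond of the dienol ether is cut, then the bond between C3 and the methylene carbon that becomes C3''. C3 is the α-carbon of the unit 1 ketone and the natural nucleophile, and 9 brings C3'', C4'', C4a'' and C8a'' in one piece. The bond must be made without a free enolate, which would expel the phenoxide and racemise C2, so an enol silane and a radical are used. The trans relation follows from approach anti to the C2 aryl group.

7 to 6, then 6 to 4 and 5. The O–Si bond is cut, then the C2–aryl bond. C2 is the one centre that cannot be relayed from another, and a catalytic asymmetric conjugate arylation of a chromone sets it absolutely; cyclisation of a chalcone would give a racemate. The forward step must work on an electron-rich chromone and protonate without ring opening.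

4 to 2 to 1. The O1–C2 and C2–C3 bonds are cut (a one-carbon insertion between the phenol and the acetyl group), then the two O–benzyl bonds. This reaches a commercial acetophenone. The forward steps need only regioselective benzylation that leaves the chelated phenol free.

## Other disconnections considered

Alternative 1: The cut is at C2–C3 and C2''–C3'', with the C3–C3'' bond supplied by the alkene of the dienophile. In the forward direction (1E,3E)-1,4-bis(4-methoxyphenyl)buta-1,3-diene A1 and maleic anhydride A2 would combine in an endo Diels–Alder reaction to the all-cis meso anhydride A3.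
- In favour: the diene and dienophile classes are textbook cases, one step fixes the relative configuration of all four carbons, and a desymmetrising alcoholysis of the anhydride could set the absolute configuration and tell the two halves apart.
- Against: in A3 the carbons that become C2 and C2'' carry an alkene carbon where the target has O1 and O1''. The cyclohexene would have to be cleaved and each benzylic carbon would need a carbon-to-oxygen exchange with full stereochemical fidelity. Both aryl ketones would have to be built from the anhydride carbonyls beside epimerisable centres. C2 and C2'' are mirror-related in A3 but both S in the target, so one heterocycle would have to close with inversion and the other with retention.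
- Comparison: A3 holds the stereocentres but none of the four rings of the target, whereas 15 lacks only one ring. On mechanism the alternative is the better: its key step has closer precedent than step 11 and creates four stereocentres where step 11 creates none. On step economy it is clearly worse, since step 11 is followed by one deprotection and A3 by a long sequence of cleavage, oxygen installation, acylation and two different ring closures.

Alternative 2: The cut is the central C3–C3'' bond. Direct irradiation of the (2S,2''S)-4,4''-bi(2H-chromene) A4 would close the diene C3=C4–C4''=C3'' by a disrotatory 4π-electrocyclisation to the cis-fused cyclobutene A5, and later cleavage of C4=C4'' would release both ketones.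
- In favour: this is the most convergent plan. Each half could be made separately with its C2 centre set by the same kind of asymmetric arylation as in step 3. The cis ring fusion fixes the C3/C3'' relation by orbital symmetry. Because both C2 centres are S, one half must become trans and the other cis, which is the pattern of the target.
- Against: which half becomes trans depends only on the direction of disrotation, and the two directions differ only in remote ring A substituents, so no bias is evident and both diastereomers are to be expected. 2H-Chromenes can also open photochemically to o-quinone methides, the s-cis diene is crowded by the two peri alkoxy groups, and oxidative cleavage of a tetrasubstituted alkene has to be done among electron-rich arenes and would expose an epimerisable cis centre.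
- Comparison: in convergence and in making the central bond directly the alternative is the better, and its step count should be equal or lower. It is weaker where it matters most: the chosen plan has a control element for each stereochemical decision (endo rule for cis, an allylic stereocentre for the C3/C3'' relation), the alternative has none for its decisive selectivity.

Alternative 3: The cut is C2–C3 of unit 1. Rh2(PTTL)4 of the required handedness would convert the diazo ketone A6 into a carbene at C3 that inserts into the OCH2 C–H bond of an ortho 4-methoxybenzyl ether, giving the (2S,3R)-flavanone A7 that carries unit 2 as a flavon-3-yl group.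
- In favour: C2 and C3 would be created together under catalyst control, the benzyl ether supplies both C2 and ring B, and the flat flavone avoids epimerisable centres in unit 2 until late. A later syn hydrogenation of C2''=C3'' would give the cis relation by mechanism.
- Against: the insertion is a 1,6-process, while the ether oxygen sits where a five-membered oxonium ylide can form and pass on by a [1,2]-shift of the benzyl group, a well-known course for 2-alkoxyaryl diazo ketones. The carbene is flanked by a ketone and by the α-carbon of a chromone, a poorer donor than the aryl groups for which such catalysts are normally used. After A7, a hindered tetrasubstituted alkene must be hydrogenated on the correct face without cleaving the 4-methoxybenzyl ethers or the benzylic C–O bonds.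
- Comparison: the alternative is the better in that its key step sets two stereocentres under catalyst control and does not rely on substrate-controlled face selectivity for unit 1; in step count it is roughly equal. It is weaker because its key step competes with an established side pathway and because the sensitive cis centres are made at the very end on a crowded alkene, whereas the chosen plan makes them early and then avoids base.

Key step: step 11

Assumption: the target is read as (2S,3R,2''S,3''S), unit 1 trans and unit 2 cis. In step 3 the (S)-bisphosphine (S)-MeO-F12-BIPHEP, (S)-2,2'-bis[bis(3,4,5-trifluorophenyl)phosphino]-6,6'-dimethoxybiphenyl, is taken to give the 2S product; if the sense of induction is the opposite, the (R)-ligand is used and nothing else changes.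

## Steps

Step 1
Reactants: 1 2,4,6-trihydroxyacetophenone
Product: 2 1-[2,4-bis(benzyloxy)-6-hydroxyphenyl]ethan-1-one
Conditions: BnBr (2.1 equiv), K2CO3, DMF, 23 °C
Reagents that add atoms: benzyl bromide, BrCc1ccccc1
Why: Williamson etherification; the hydroxyl hydrogen-bonded to the acetyl group is the least nucleophilic, so two equivalents of halide should alkylate the 4-OH and one 2-OH and leave the chelated phenol needed for ring closure in step 2.

Step 2
Reactants: 2 1-[2,4-bis(benzyloxy)-6-hydroxyphenyl]ethan-1-one
Product: 4 5,7-bis(benzyloxy)-4H-chromen-4-one, via enaminone 3 (not isolated)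
Conditions: Me2NCH(OMe)2, toluene, 100 °C; then conc. HCl, CH2Cl2, 23 °C
Reagents that add atoms: N,N-dimethylformamide dimethyl acetal, COC(OC)N(C)C
Why: Condensation of the methyl ketone with the amide acetal gives the enaminone, and acid then drives addition of the phenol to the enamine carbon with loss of dimethylamine (enaminone route to chromones). The acetal carbon becomes C2.

Step 3
Reactants: 4 5,7-bis(benzyloxy)-4H-chromen-4-one; 5 4-methoxyphenylboronic acid
Product: 6 (2S)-5,7-bis(benzyloxy)-2-(4-methoxyphenyl)chroman-4-one
Conditions: [Rh(OH)(cod)]2 (3 mol %), (S)-MeO-F12-BIPHEP (7 mol %), toluene/H2O (20:1), 50 °C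
Reagents that add atoms: none
Why: Rhodium-catalysed asymmetric 1,4-addition of an arylboronic acid to a chromone; the aryl–rhodium species adds to C2 on the face selected by the biaryl bisphosphine, and water protonates the rhodium oxa-π-allyl intermediate without a free enolate, so the ring should not open. This step sets the absolute configuration (C2, S) from which all other centres are relayed.

Step 4
Reactants: 6 (2S)-5,7-bis(benzyloxy)-2-(4-methoxyphenyl)chroman-4-one
Product: 7 (2S)-5,7-bis(benzyloxy)-2-(4-methoxyphenyl)-4-(trimethylsilyloxy)-2H-chromene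
Conditions: TMSOTf, Et3N, CH2Cl2, 0 °C
Reagents that add atoms: trimethylsilyl trifluoromethanesulfonate, C[Si](C)(C)OS(=O)(=O)C(F)(F)F
Why: Soft enolisation (O-silylation of the ketone, then deprotonation at C3 by the amine) gives the enol silane without a metal enolate, which would expel the phenoxide by E1cB and racemise C2.

Step 5
Reactants: 8 (E)-1-methoxy-3-(trimethylsilyloxy)buta-1,3-diene
Product: 9 (E)-1-bromo-4-methoxybut-3-en-2-one
Conditions: NBS, THF, −78 → 0 °C
Reagents that add atoms: N-bromosuccinimide, O=C1CCC(=O)N1Br
Why: α-Halogenation of a silyl enol ether; the CH2 terminus is the most nucleophilic carbon, and loss of the silyl group gives the bromomethyl ketone with the β-methoxy enone intact.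

Step 6
Reactants: 7 (2S)-5,7-bis(benzyloxy)-2-(4-methoxyphenyl)-4-(trimethylsilyloxy)-2H-chromene; 9 (E)-1-bromo-4-methoxybut-3-en-2-one
Product: 10 (2S,3R)-5,7-bis(benzyloxy)-3-[(3E)-4-methoxy-2-oxobut-3-en-1-yl]-2-(4-methoxyphenyl)chroman-4-one
Conditions: fac-Ir(ppy)3 (1 mol %), 2,6-lutidine, MeCN, blue LEDs, 23 °C
Reagents that add atoms: none
Why: Photoredox radical alkylation of a silyl enol ether with an α-bromo ketone; the excited iridium complex reduces 9 to an electrophilic α-keto radical that adds to C3, and oxidation of the resulting α-silyloxy benzylic radical with loss of the silyl group gives the 1,4-diketone under neutral conditions. C3 is set by approach anti to the C2 aryl group (2,3-trans, 3R), which is also the more stable diequatorial arrangement.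

Step 7
Reactants: 10 (2S,3R)-5,7-bis(benzyloxy)-3-[(3E)-4-methoxy-2-oxobut-3-en-1-yl]-2-(4-methoxyphenyl)chroman-4-one
Product: 11 (2S,3R)-5,7-bis(benzyloxy)-3-[(1Z,3E)-2-(tert-butyldimethylsilyloxy)-4-methoxybuta-1,3-dien-1-yl]-2-(4-methoxyphenyl)chroman-4-one
Conditions: TBSOTf (1.1 equiv), Et3N, Et2O, −78 → 0 °C
Reagents that add atoms: tert-butyldimethylsilyl trifluoromethanesulfonate, CC(C)(C)[Si](C)(C)OS(=O)(=O)C(F)(F)F
Why: Soft enolisation of the vinylogous ester, the more Lewis-basic carbonyl, toward its only α-CH2 gives the 1-methoxy-3-silyloxy diene; the (Z)-enol ether, with the C3 substituent outward on the diene, is expected as for other 4-substituted dienes of this class. The aryl ketone of unit 1 is shielded by the peri benzyloxy group and has only a tertiary α-hydrogen.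

Step 8
Reactants: 11 (2S,3R)-5,7-bis(benzyloxy)-3-[(1Z,3E)-2-(tert-butyldimethylsilyloxy)-4-methoxybuta-1,3-dien-1-yl]-2-(4-methoxyphenyl)chroman-4-one; 12 4-methoxybenzaldehyde
Product: 15 (2S,3R)-5,7-bis(benzyloxy)-3-[(2S,3S)-5-bromo-2-(4-methoxyphenyl)-4-oxo-3,4-dihydro-2H-pyran-3-yl]-2-(4-methoxyphenyl)chroman-4-one, via enol silane cycloadduct 13 (not isolated), via bromo ketone acetal 14 (not isolated)
Conditions: Eu(fod)3 (10 mol %), CH2Cl2, 23–40 °C; then NBS, THF, −78 °C; then Et3N, −78 → 0 °C
Reagents that add atoms: N-bromosuccinimide, O=C1CCC(=O)N1Br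
Why: Lanthanide-catalysed hetero-Diels–Alder reaction of an aldehyde with a 1-methoxy-3-silyloxy diene; the mild Lewis acid favours the concerted endo pathway (aryl endo, C3'' substituent outward), which gives the 2'',3''-cis ring and keeps the enol silane of 13. With C3–H eclipsing the enol ether to relieve allylic strain, the aldehyde should add to the diene face beside the C4 carbonyl and away from the aryl-bearing C2, which gives 3''S. NBS then brominates the enol silane, which is far more reactive than the benzyloxy arene, and triethylamine eliminates methanol (E1cB) to the α-bromo enone.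

Step 9
Reactants: 16 methyl acetoacetate
Product: 17 methyl (E)-3-methoxybut-2-enoate
Conditions: HC(OMe)3, H2SO4 (cat.), MeOH, 23 °C
Reagents that add atoms: trimethyl orthoformate, COC(OC)OC
Why: Acid-catalysed ketalisation of the ketone and loss of methanol give the conjugated enol ether (O-methylation of a β-keto ester).

Step 10
Reactants: 17 methyl (E)-3-methoxybut-2-enoate
Product: 18 1,3-dimethoxy-1-(trimethylsilyloxy)buta-1,3-diene
Conditions: LDA, THF, −78 °C; then TMSCl
Reagents that add atoms: chlorotrimethylsilane, C[Si](C)(C)Cl
Why: γ-Deprotonation gives the extended enolate, which is silylated on oxygen to the ketene acetal diene. The geometry of the new double bond does not matter because that carbon becomes aromatic.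

Step 11
Reactants: 15 (2S,3R)-5,7-bis(benzyloxy)-3-[(2S,3S)-5-bromo-2-(4-methoxyphenyl)-4-oxo-3,4-dihydro-2H-pyran-3-yl]-2-(4-methoxyphenyl)chroman-4-one; 18 1,3-dimethoxy-1-(trimethylsilyloxy)buta-1,3-diene
Product: 21 (2S,3R)-5,7-bis(benzyloxy)-3-[(2S,3S)-5-hydroxy-7-methoxy-2-(4-methoxyphenyl)-4-oxochroman-3-yl]-2-(4-methoxyphenyl)chroman-4-one, via bromo cycloadduct 19 (not isolated), via aryl silyl ether 20 (not isolated)
Conditions: 18 (4 equiv), 2,4,6-collidine (2 equiv), toluene, 105 °C (sealed tube); then moist SiO2, CH2Cl2, 23 °C
Reagents that add atoms: none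
Why: Proposed new method: the electron-rich CH2 terminus of 18 should bond to C8a'', the β-carbon of the α-bromo enone of 15 and its most electrophilic site, while the ketene acetal carbon bonds to the bromine-bearing C4a'', in a strongly asynchronous thermal [4+2] addition that may also run as conjugate addition followed by 6-(enolexo)-exo-trig attack of the C4a'' enolate carbon on the ketene-acetal-derived oxocarbenium carbon; both courses give 19. The closest known reaction type is the Diels–Alder benzannulation of 1,3-dioxygenated silyloxydienes with 2-haloquinones and 2-halocycloalkenones, in which the halogen activates the dienophile and fixes the orientation; a 5-bromo-2,3-dihydropyran-4-one, whose ring oxygen lowers the dienophilicity, has no precedent, hence the excess of diene and the raised temperature. The new six-membered carbocycle closes through the bonds C8a''–C8'' and C4a''–C5''. The three sp3 centres formed in 19 (C4a'', C8a'', C5'') are transient and vanish on aromatisation, so no facial selectivity is needed and no stereocentre is set. Aromatisation should follow by ionisation of the doubly activated silyl methyl ketal at C5'' with loss of methanol and collidine-assisted loss of HBr across C4a''–C8a'', both driven by the gain of aromaticity, to give 20, and the peri aryl silyl ether is then hydrolysed on silica to the hydrogen-bonded phenol. The selectivity that matters is the orientation: it puts the oxygen that ends as the free hydroxyl at C5'' and the enol ether methoxy group at C7'', so the methylation pattern needs no protecting group. Chemoselectivity rests on C4a''=C8a'' being the only activated alkene, since both carbonyl groups of unit 1 and the new one are aryl ketones without a conjugated double bond. The collidine buffer is too weak a base to enolise C4'' toward C3'', which should keep the cis centre and both benzylic C–O bonds intact.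

Step 12
Reactants: 21 (2S,3R)-5,7-bis(benzyloxy)-3-[(2S,3S)-5-hydroxy-7-methoxy-2-(4-methoxyphenyl)-4-oxochroman-3-yl]-2-(4-methoxyphenyl)chroman-4-one
Product: 22 (2S,3R)-5,7-dihydroxy-3-[(2S,3S)-5-hydroxy-7-methoxy-2-(4-methoxyphenyl)-4-oxochroman-3-yl]-2-(4-methoxyphenyl)chroman-4-one
Conditions: H2 (1 atm), Pd/C (10 %), EtOAc, 23 °C
Reagents that add atoms: none
Why: Hydrogenolysis of aryl benzyl ethers under neutral conditions that neither enolise C3/C3'' nor open the pyranone rings. The reaction is stopped once both benzyl groups are gone so that the benzylic C2–O bonds are not reduced.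

## Compound list

1 | 2,4,6-trihydroxyacetophenone | CC(=O)c1c(O)cc(O)cc1O | starting material
2 | 1-[2,4-bis(benzyloxy)-6-hydroxyphenyl]ethan-1-one | CC(=O)c1c(O)cc(OCc2ccccc2)cc1OCc1ccccc1 | intermediate
3 | (E)-1-[2,4-bis(benzyloxy)-6-hydroxyphenyl]-3-(dimethylamino)prop-2-en-1-one (not isolated) | CN(C)/C=C/C(=O)c1c(O)cc(OCc2ccccc2)cc1OCc1ccccc1 | intermediate
4 | 5,7-bis(benzyloxy)-4H-chromen-4-one | O=c1ccoc2cc(OCc3ccccc3)cc(OCc3ccccc3)c12 | intermediate
5 | 4-methoxyphenylboronic acid | COc1ccc(B(O)O)cc1 | starting material
6 | (2S)-5,7-bis(benzyloxy)-2-(4-methoxyphenyl)chroman-4-one | COc1ccc([C@H]2Oc3cc(OCc4ccccc4)cc(OCc4ccccc4)c3C(=O)C2)cc1 | intermediate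
7 | (2S)-5,7-bis(benzyloxy)-2-(4-methoxyphenyl)-4-(trimethylsilyloxy)-2H-chromene | COc1ccc([C@H]2Oc3cc(OCc4ccccc4)cc(OCc4ccccc4)c3C(O[Si](C)(C)C)=C2)cc1 | intermediate
8 | (E)-1-methoxy-3-(trimethylsilyloxy)buta-1,3-diene | CO/C=C/C(=C)O[Si](C)(C)C | starting material
9 | (E)-1-bromo-4-methoxybut-3-en-2-one | CO/C=C/C(=O)CBr | intermediate
10 | (2S,3R)-5,7-bis(benzyloxy)-3-[(3E)-4-methoxy-2-oxobut-3-en-1-yl]-2-(4-methoxyphenyl)chroman-4-one (2,3-trans) | COc1ccc([C@H]2Oc3cc(OCc4ccccc4)cc(OCc4ccccc4)c3C(=O)[C@@H]2CC(=O)/C=C/OC)cc1 | intermediate
11 | (2S,3R)-5,7-bis(benzyloxy)-3-[(1Z,3E)-2-(tert-butyldimethylsilyloxy)-4-methoxybuta-1,3-dien-1-yl]-2-(4-methoxyphenyl)chroman-4-one | COc1ccc([C@H]2Oc3cc(OCc4ccccc4)cc(OCc4ccccc4)c3C(=O)[C@@H]2/C=C(\O[Si](C)(C)C(C)(C)C)/C=C/OC)cc1 | intermediate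
12 | 4-methoxybenzaldehyde | COc1ccc(C=O)cc1 | starting material
13 | (2S,3R)-5,7-bis(benzyloxy)-3-[(2S,3S,6R)-4-(tert-butyldimethylsilyloxy)-6-methoxy-2-(4-methoxyphenyl)-3,6-dihydro-2H-pyran-3-yl]-2-(4-methoxyphenyl)chroman-4-one (2,3,6-all-cis pyran; not isolated) | COc1ccc([C@H]2Oc3cc(OCc4ccccc4)cc(OCc4ccccc4)c3C(=O)[C@@H]2[C@@H]2C(O[Si](C)(C)C(C)(C)C)=C[C@H](OC)O[C@@H]2c2ccc(OC)cc2)cc1 | intermediate
14 | (2S,3R)-5,7-bis(benzyloxy)-3-[(2S,3S,6R)-5-bromo-6-methoxy-2-(4-methoxyphenyl)-4-oxotetrahydro-2H-pyran-3-yl]-2-(4-methoxyphenyl)chroman-4-one (configuration at the bromine-bearing carbon not controlled; not isolated) | COc1ccc([C@H]2Oc3cc(OCc4ccccc4)cc(OCc4ccccc4)c3C(=O)[C@@H]2[C@@H]2C(=O)C(Br)[C@H](OC)O[C@@H]2c2ccc(OC)cc2)cc1 | intermediate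
15 | (2S,3R)-5,7-bis(benzyloxy)-3-[(2S,3S)-5-bromo-2-(4-methoxyphenyl)-4-oxo-3,4-dihydro-2H-pyran-3-yl]-2-(4-methoxyphenyl)chroman-4-one | COc1ccc([C@H]2Oc3cc(OCc4ccccc4)cc(OCc4ccccc4)c3C(=O)[C@@H]2[C@@H]2C(=O)C(Br)=CO[C@@H]2c2ccc(OC)cc2)cc1 | intermediate
16 | methyl acetoacetate | CC(=O)CC(=O)OC | starting material
17 | methyl (E)-3-methoxybut-2-enoate | CO/C(C)=C/C(=O)OC | intermediate
18 | 1,3-dimethoxy-1-(trimethylsilyloxy)buta-1,3-diene (ketene acetal geometry not controlled and immaterial) | C=C(OC)C=C(OC)O[Si](C)(C)C | intermediate
19 | [4+2] adduct of 15 and 18: unit 2 as the 4a''-bromo-5'',7''-dimethoxy-5''-(trimethylsilyloxy)-4a'',5'',8'',8a''-tetrahydrochroman-4-one, cis ring fusion, new sp3 centres transient and unspecified (not isolated) | COc1ccc([C@H]2Oc3cc(OCc4ccccc4)cc(OCc4ccccc4)c3C(=O)[C@@H]2[C@@H]2C(=O)C3(Br)C(OC)(O[Si](C)(C)C)C=C(OC)CC3O[C@@H]2c2ccc(OC)cc2)cc1 | intermediate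
20 | (2S,3R)-5,7-bis(benzyloxy)-3-[(2S,3S)-7-methoxy-2-(4-methoxyphenyl)-4-oxo-5-(trimethylsilyloxy)chroman-3-yl]-2-(4-methoxyphenyl)chroman-4-one (not isolated) | COc1ccc([C@H]2Oc3cc(OCc4ccccc4)cc(OCc4ccccc4)c3C(=O)[C@@H]2[C@@H]2C(=O)c3c(O[Si](C)(C)C)cc(OC)cc3O[C@@H]2c2ccc(OC)cc2)cc1 | intermediate
21 | (2S,3R)-5,7-bis(benzyloxy)-3-[(2S,3S)-5-hydroxy-7-methoxy-2-(4-methoxyphenyl)-4-oxochroman-3-yl]-2-(4-methoxyphenyl)chroman-4-one | COc1ccc([C@H]2Oc3cc(OCc4ccccc4)cc(OCc4ccccc4)c3C(=O)[C@@H]2[C@@H]2C(=O)c3c(O)cc(OC)cc3O[C@@H]2c2ccc(OC)cc2)cc1 | intermediate
22 | (2S,3R)-5,7-dihydroxy-3-[(2S,3S)-5-hydroxy-7-methoxy-2-(4-methoxyphenyl)-4-oxochroman-3-yl]-2-(4-methoxyphenyl)chroman-4-one | COc1ccc([C@H]2Oc3cc(O)cc(O)c3C(=O)[C@@H]2[C@@H]2C(=O)c3c(O)cc(OC)cc3O[C@@H]2c2ccc(OC)cc2)cc1 | target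

## Step count and least certain steps

Total step count: 12. Longest linear sequence: 9 steps (steps 1, 2, 3, 4, 6, 7, 8, 11, 12); steps 5, 9 and 10 prepare the side components 9 and 18.

Step 11 (key step). The most likely failure is sluggish cycloaddition, because the ring oxygen donates into the enone, with 18 decaying thermally before 15 is consumed. Other risks are arrest after the first C–C bond without ring closure, hydrolysis of the C7'' enol ether before aromatisation (which would lose the methyl group), and slow epimerisation of C3'' on long heating. Speeding the reaction with a silyl triflate would make it stepwise and put C3'' at risk, so it is not the fallback.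

The fallback uses known reactions only and brings ring A of unit 2 in ready-made; it sets out from 7 and comes back at 21. Commercial 1-(2,6-dihydroxy-4-methoxyphenyl)ethan-1-one would be silylated (TBSOTf, 2,6-lutidine) to 1-[2,6-bis(tert-butyldimethylsilyloxy)-4-methoxyphenyl]ethan-1-one F1 and brominated through its enol silane (LiHMDS, TMSCl, then NBS) to 2-bromo-1-[2,6-bis(tert-butyldimethylsilyloxy)-4-methoxyphenyl]ethan-1-one F2. Radical alkylation of 7 with F2 under the conditions of step 6, for which phenacyl bromides are the standard partners, should give the 2,3-trans 1,4-diketone F3. Enolisation of its aroylmethylene group with Cy2BCl/Et3N and addition to 12 would give the anti-aldol adduct F4, and HF·pyridine would free the two phenols to give the diphenol F5. A Mitsunobu etherification (PPh3, DIAD) would then close the pyranone ring by attack of one phenol on the activated carbinol with inversion, which turns the anti aldol into the 2'',3''-cis flavanone 21; the second, hydrogen-bonded phenol stays as the C5'' hydroxyl. The face selectivity of the aldol step and partial ionisation at the 4-methoxybenzylic carbinol are the weak points of this sequence.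

Step 8. The electron-rich aldehyde and the bulky diene terminus may make the cycloaddition slow. Face selectivity at C3'' rests on a conformational model and may be modest. A stepwise aldol pathway would erode the cis selectivity, premature loss of the silyl group would prevent the bromination, and the amine could epimerise C3'' if the elimination is prolonged.

The fallback replaces the cycloaddition by a closed-transition-state aldol reaction; it sets out from 10 and comes back at 15. The (Z)-boron enolate of 10 (n-Bu2BOTf, i-Pr2NEt, CH2Cl2, −78 °C; a diisopinocampheylboron triflate if reagent control of the face is needed) would add to 12 to give the syn-aldol adduct F6. PPTS would close F6 by oxa-Michael addition and loss of methanol, with retention at C2'', to the cis-dihydropyranone F7. NBS (1.0 equiv, CH2Cl2, 0 °C) would then brominate C5 of the vinylogous ester to give 15. Any bromine that entered ring A of unit 1 in this last operation would be an aryl bromide, which should be reduced in step 12.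

Step 6. The radical chain may be inefficient with this particular bromo ketone (reduction of 9 without addition, or its decomposition), and the silyl bromide formed may attack the enol ether if the buffer is insufficient.

The fallback gives up the radical pathway for a two-electron alkylation; it sets out from 7 and comes back at 10, with no new compound. The lithium enolate would be generated regiospecifically from 7 with MeLi (THF, −78 °C) and alkylated at once with 9 by SN2 displacement, kept at −78 °C to outrun E1cB ring opening.

Step 3. The electron-rich chromone may react slowly, with protodeboronation of 5 competing, and the enantioselectivity may fall short.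

The fallback builds the flavanone classically and resolves it; it sets out from 2 and comes back at 6. A Claisen–Schmidt condensation of 2 with 12 (KOH, EtOH) would give the chalcone (E)-1-[2,4-bis(benzyloxy)-6-hydroxyphenyl]-3-(4-methoxyphenyl)prop-2-en-1-one F8, and NaOAc in hot ethanol would cyclise it to the racemic flavanone F9. Kinetic resolution by asymmetric transfer hydrogenation (RuCl(p-cymene)[(R,R)-TsDPEN] or its antipode, HCO2H/Et3N), with the catalyst chosen so that the 2R ketone is reduced faster, would leave 6 and convert the unwanted enantiomer into the cis-flavan-4-ol F10, which is separated. At most half of the material can be carried on.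

## Further compounds

F1 | step 11 | 1-[2,6-bis(tert-butyldimethylsilyloxy)-4-methoxyphenyl]ethan-1-one | CC(=O)c1c(O[Si](C)(C)C(C)(C)C)cc(OC)cc1O[Si](C)(C)C(C)(C)C
F2 | step 11 | 2-bromo-1-[2,6-bis(tert-butyldimethylsilyloxy)-4-methoxyphenyl]ethan-1-one | BrCC(=O)c1c(O[Si](C)(C)C(C)(C)C)cc(OC)cc1O[Si](C)(C)C(C)(C)C
F3 | step 11 | (2S,3R)-5,7-bis(benzyloxy)-3-{2-[2,6-bis(tert-butyldimethylsilyloxy)-4-methoxyphenyl]-2-oxoethyl}-2-(4-methoxyphenyl)chroman-4-one | COc1ccc([C@H]2Oc3cc(OCc4ccccc4)cc(OCc4ccccc4)c3C(=O)[C@@H]2CC(=O)c2c(O[Si](C)(C)C(C)(C)C)cc(OC)cc2O[Si](C)(C)C(C)(C)C)cc1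
F4 | step 11 | (2S,3R)-5,7-bis(benzyloxy)-3-{(1R,2S)-3-[2,6-bis(tert-butyldimethylsilyloxy)-4-methoxyphenyl]-1-hydroxy-1-(4-methoxyphenyl)-3-oxopropan-2-yl}-2-(4-methoxyphenyl)chroman-4-one (anti aldol) | COc1ccc([C@H]2Oc3cc(OCc4ccccc4)cc(OCc4ccccc4)c3C(=O)[C@@H]2[C@@H]([C@@H](O)c2ccc(OC)cc2)C(=O)c2c(O[Si](C)(C)C(C)(C)C)cc(OC)cc2O[Si](C)(C)C(C)(C)C)cc1
F5 | step 11 | (2S,3R)-5,7-bis(benzyloxy)-3-[(1R,2S)-3-(2,6-dihydroxy-4-methoxyphenyl)-1-hydroxy-1-(4-methoxyphenyl)-3-oxopropan-2-yl]-2-(4-methoxyphenyl)chroman-4-one | COc1ccc([C@H]2Oc3cc(OCc4ccccc4)cc(OCc4ccccc4)c3C(=O)[C@@H]2[C@@H]([C@@H](O)c2ccc(OC)cc2)C(=O)c2c(O)cc(OC)cc2O)cc1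
F6 | step 8 | (2S,3R)-5,7-bis(benzyloxy)-3-[(1S,2S,4E)-1-hydroxy-5-methoxy-1-(4-methoxyphenyl)-3-oxopent-4-en-2-yl]-2-(4-methoxyphenyl)chroman-4-one (syn aldol) | COc1ccc([C@H]2Oc3cc(OCc4ccccc4)cc(OCc4ccccc4)c3C(=O)[C@@H]2[C@@H]([C@H](O)c2ccc(OC)cc2)C(=O)/C=C/OC)cc1
F7 | step 8 | (2S,3R)-5,7-bis(benzyloxy)-2-(4-methoxyphenyl)-3-[(2S,3S)-2-(4-methoxyphenyl)-4-oxo-3,4-dihydro-2H-pyran-3-yl]chroman-4-one | COc1ccc([C@H]2Oc3cc(OCc4ccccc4)cc(OCc4ccccc4)c3C(=O)[C@@H]2[C@@H]2C(=O)C=CO[C@@H]2c2ccc(OC)cc2)cc1
F0 | step 6 | none | none
F8 | step 3 | (E)-1-[2,4-bis(benzyloxy)-6-hydroxyphenyl]-3-(4-methoxyphenyl)prop-2-en-1-one | COc1ccc(/C=C/C(=O)c2c(O)cc(OCc3ccccc3)cc2OCc2ccccc2)cc1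
F9 | step 3 | rac-5,7-bis(benzyloxy)-2-(4-methoxyphenyl)chroman-4-one | COc1ccc(C2Oc3cc(OCc4ccccc4)cc(OCc4ccccc4)c3C(=O)C2)cc1
F10 | step 3 | (2R,4R)-5,7-bis(benzyloxy)-2-(4-methoxyphenyl)chroman-4-ol (cis) | COc1ccc([C@@H]2Oc3cc(OCc4ccccc4)cc(OCc4ccccc4)c3[C@H](O)C2)cc1
A1 | alternative 1 | (1E,3E)-1,4-bis(4-methoxyphenyl)buta-1,3-diene | COc1ccc(/C=C/C=C/c2ccc(OC)cc2)cc1
A2 | alternative 1 | maleic anhydride | O=C1OC(=O)C=C1
A3 | alternative 1 | all-cis-3,6-bis(4-methoxyphenyl)cyclohex-4-ene-1,2-dicarboxylic anhydride (meso) | [C@@H]1(c3ccc(OC)cc3)C=C[C@H](c3ccc(OC)cc3)[C@@H]2C(=O)OC(=O)[C@H]12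
A4 | alternative 2 | (2S,2''S)-5,7,5''-tris(benzyloxy)-7''-methoxy-2,2''-bis(4-methoxyphenyl)-2H,2''H-4,4''-bichromene | COc1ccc([C@H]2Oc3cc(OCc4ccccc4)cc(OCc4ccccc4)c3C(=C2)C2=C[C@@H](c3ccc(OC)cc3)Oc3cc(OC)cc(OCc4ccccc4)c23)cc1
A5 | alternative 2 | cis-fused cyclobutene from A4 (C3–C3'' bonded, C4=C4'' double bond, unit 1 2,3-trans, unit 2 2'',3''-cis) | COc1ccc([C@H]2Oc3cc(OCc4ccccc4)cc(OCc4ccccc4)c3C5=C6c3c(OCc4ccccc4)cc(OC)cc3O[C@H](c3ccc(OC)cc3)[C@@H]6[C@H]25)cc1
A6 | alternative 3 | 2-diazo-2-[7-methoxy-5-(4-methoxybenzyloxy)-2-(4-methoxyphenyl)-4-oxo-4H-chromen-3-yl]-1-[2,4,6-tris(4-methoxybenzyloxy)phenyl]ethan-1-one | COc1ccc(COc2cc(OCc3ccc(OC)cc3)c(C(=O)C(=[N+]=[N-])c3c(-c4ccc(OC)cc4)oc4cc(OC)cc(OCc5ccc(OC)cc5)c4c3=O)c(OCc3ccc(OC)cc3)c2)cc1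
A7 | alternative 3 | (2S,3R)-5,7-bis(4-methoxybenzyloxy)-3-[7-methoxy-5-(4-methoxybenzyloxy)-2-(4-methoxyphenyl)-4-oxo-4H-chromen-3-yl]-2-(4-methoxyphenyl)chroman-4-one | COc1ccc([C@H]2Oc3cc(OCc4ccc(OC)cc4)cc(OCc4ccc(OC)cc4)c3C(=O)[C@@H]2c2c(-c3ccc(OC)cc3)oc3cc(OC)cc(OCc4ccc(OC)cc4)c3c2=O)cc1
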